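## Retrosynthetic overview

1. The oxazole ring is closed last: 27 from aminoresorcinol 26 and trimethyl orthoacetate, with the nitrogen brought in by azo coupling on resorcinol 24.
2. Key step: the cis-decalin of 24 (C5 quaternary centre, cis ring fusion, C3=C4 alkene) comes from the trans-fused tertiary alcohol 22 by ionisation, an anti 1,2-methyl shift (C4 to C5) and hydride capture of the resulting allyl cation.
3. Ring A of 22 is closed by ring-closing metathesis of diene 21, made from ketone 18 and prenylmagnesium chloride.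
4. Ketone 18 (C9, C10) comes from (S)-3,4-dimethylcyclohexenone 6, the benzylic Grignard reagent 15 (from resorcinol) and allyl bromide; 6 (C8) comes from propanal and methyl vinyl ketone by organocatalysis.
5. Ring order: ring B (aldol condensation), then ring A (metathesis), then the oxazole ring; the benzene ring is bought as resorcinol.

Assumption: the target is taken exactly as drawn, i.e. the cis-fused (1R,2S,4aR,8aS) decalin; labels C1–C10 in the text use clerodane numbering (C9 bears the arylmethyl group, C5 and C10 are the ring-fusion atoms).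

## Route

Step 1
Reactants: 1 propanal; 2 but-3-en-2-one (methyl vinyl ketone)
Product: 4 (S)-4-methylcyclohex-2-en-1-one, via (S)-2-methyl-5-oxohexanal 3 (not isolated)
Conditions: (R)-α,α-diphenylprolinol methyl ether (5 mol %), ethyl 3,4-dihydroxybenzoate (20 mol %), neat, 4 °C; excess 1 evaporated; then aq KOH (20 mol %), n-Bu4NOH (cat.), Et2O–THF, reflux
Reagents that add atoms: none
Why: Enamine-catalysed Michael addition sets the methyl-bearing centre (future C8) under catalyst control (the (R)-catalyst is expected to give the (S)-aldehyde), and the intramolecular aldol condensation (Robinson-type cyclodehydration) then closes ring B without touching that centre.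

Step 2
Reactants: 4 (S)-4-methylcyclohex-2-en-1-one
Product: 6 (S)-3,4-dimethylcyclohex-2-en-1-one, via bromomagnesium enolate 5 (not isolated)
Conditions: MeMgBr, CuBr·SMe2 (5 mol %), THF, −78 °C; then N-tert-butylbenzenesulfinimidoyl chloride, −78 °C → rt
Reagents that add atoms: methylmagnesium bromide, C[Mg]Br
Why: Copper-catalysed conjugate addition followed by one-pot Mukaiyama dehydrogenation of the enolate (sulfenylation then syn-elimination) gives net β-methylation, and the C4 stereocentre (γ to the carbonyl) is not touched.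

Step 3
Reactants: 7 resorcinol
Product: 8 1,3-bis(methoxymethoxy)benzene
Conditions: MOMCl, i-Pr2NEt, CH2Cl2, 0 °C → rt
Reagents that add atoms: chloromethyl methyl ether, COCCl
Why: O-alkylation (acetal protection) gives MOM ethers that direct the metalation in step 6 and come off under mild acid in step 11.

Step 4
Reactants: 8 1,3-bis(methoxymethoxy)benzene
Product: 9 1-bromo-2,4-bis(methoxymethoxy)benzene
Conditions: NBS, MeCN, 0 °C
Reagents that add atoms: N-bromosuccinimide, O=C1CCC(=O)N1Br
Why: Electrophilic aromatic bromination goes to the unhindered position that is para to one OMOM group and ortho to the other.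

Step 5
Reactants: 9 1-bromo-2,4-bis(methoxymethoxy)benzene
Product: 10 1-methoxy-2,4-bis(methoxymethoxy)benzene
Conditions: NaOMe, CuBr (10 mol %), MeOH–DMF, 110 °C
Reagents that add atoms: sodium methoxide, C[O-].[Na+]
Why: Copper-catalysed Ullmann-type methoxylation of the aryl bromide installs the methoxy group of the target, and MOM acetals are stable to methoxide.

Step 6
Reactants: 10 1-methoxy-2,4-bis(methoxymethoxy)benzene
Product: 12 [3-methoxy-2,6-bis(methoxymethoxy)phenyl]methanol, via aryllithium 11 (not isolated)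
Conditions: n-BuLi, THF, 0 °C; (CH2O)n, −78 °C → rt
Reagents that add atoms: paraformaldehyde (as formaldehyde), C=O
Why: Directed ortho-metalation occurs at the position flanked by the two OMOM groups, the most acidic ring C–H, and the aryllithium is hydroxymethylated.

Step 7
Reactants: 12 [3-methoxy-2,6-bis(methoxymethoxy)phenyl]methanol
Product: 13 2-(chloromethyl)-4-methoxy-1,3-bis(methoxymethoxy)benzene (ArCH2Cl; Ar = 3-methoxy-2,6-bis(methoxymethoxy)phenyl from here on)
Conditions: MsCl, Et3N, CH2Cl2, −10 °C → rt; used crude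
Reagents that add atoms: methanesulfonyl chloride, CS(=O)(=O)Cl
Why: The electron-rich benzylic mesylate is displaced in situ by chloride (nucleophilic substitution) under non-acidic conditions that spare the MOM acetals.

Step 8
Reactants: 13 ArCH2Cl; 6 (S)-3,4-dimethylcyclohex-2-en-1-one; 14 allyl bromide
Product: 18 (2S,3R,4S)-3-(ArCH2)-3,4-dimethyl-2-(prop-2-en-1-yl)cyclohexan-1-one, via benzylic Grignard reagent 15 (not isolated), via silyl enol ether 16 (not isolated), via lithium enolate 17 (not isolated)
Conditions: Mg, THF, 0 °C; CuBr·SMe2 (10 mol %), TMSCl, HMPA, 6, −78 °C; concentrate; MeLi, THF, 0 °C; 14, −78 → 0 °C; NaOMe (cat.), MeOH, rt; chromatography, minor C2 epimer recycled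
Reagents that add atoms: none
Why: TMSCl/HMPA-accelerated copper-catalysed conjugate addition (Nakamura–Kuwajima conditions) delivers the benzyl group anti to the C4 methyl group and sets the quaternary centre (future C9, R), and regiospecific enolate allylation followed by base equilibration gives the more stable C2 epimer with the allyl group equatorial (future C10, S; about 3–4:1 expected from conformational analysis).

Step 9
Reactants: 18 allyl ketone; 19 1-chloro-3-methylbut-2-ene (prenyl chloride)
Product: 21 (1R,2S,3R,4S)-3-(ArCH2)-3,4-dimethyl-1-(2-methylbut-3-en-2-yl)-2-(prop-2-en-1-yl)cyclohexan-1-ol, via prenylmagnesium chloride 20 (not isolated)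
Conditions: Mg, THF, −10 °C; then 18, THF, −78 °C; H2O
Reagents that add atoms: none
Why: The allylic Grignard reagent adds through a six-membered SE2' transition state to give the 1,1-dimethylallyl carbinol, and it attacks equatorially, away from the axial C3 methyl group, so the new C–C bond is trans to the allyl group and the hydroxyl is axial (1R).

Step 10
Reactants: 21 diene alcohol
Product: 22 (4aR,7S,8R,8aS)-8-(ArCH2)-4,4,7,8-tetramethyl-1,5,6,7,8,8a-hexahydronaphthalen-4a(4H)-ol (trans-fused; 4a-OH axial)
Conditions: second-generation Grubbs catalyst (5 mol %), toluene, 80 °C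
Reagents that add atoms: none
Why: Ring-closing olefin metathesis of the two terminal alkenes, both on equatorial tethers, forms ring A as a trans-fused cyclohexene with loss of ethene and touches no stereocentre.

Step 11
Reactants: 22 trans-fused decalinol
Product: 24 2-(DecCH2)-4-methoxybenzene-1,3-diol (DecCH2 = [(1R,2S,4aR,8aS)-1,2,4a,5-tetramethyl-1,2,3,4,4a,7,8,8a-octahydronaphthalen-1-yl]methyl from here on), via MOM-protected cis-decalin 23 (not isolated)
Conditions: Tf2NH (10 mol %), Et3SiH (3 equiv), CH2Cl2, −78 → −30 °C; then MeOH, HCl (cat.), 40 °C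
Reagents that add atoms: none
Why: Proposed new method: acid-triggered ionisation of the axial tertiary C4a–OH with anti-periplanar 1,2-shift of the axial C4 methyl group (clerodane C4 to C5) inverts C4a, which turns the trans-decalin into the cis-decalin and sets the quaternary centre, and the shift is driven by formation of an allyl cation that Et3SiH reduces at its less hindered secondary terminus to leave the trisubstituted alkene, the closest known reaction types being the Westphalen-type Wagner–Meerwein methyl shift and ionic hydrogenation of allyl cations; acid methanolysis in the same flask then removes both MOM groups.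

Step 12
Reactants: 24 resorcinol
Product: 25 4-methoxy-6-[(E)-phenyldiazenyl]-2-(DecCH2)benzene-1,3-diol
Conditions: PhN2BF4, NaOAc, THF–H2O, 0 °C
Reagents that add atoms: benzenediazonium tetrafluoroborate, N#[N+]c1ccccc1.F[B-](F)(F)F
Why: Azo coupling (electrophilic aromatic substitution) occurs at the only free position that is para to one phenol and ortho to the other, which is where the nitrogen is needed.

Step 13
Reactants: 25 azo compound
Product: 27 5-methoxy-2-methyl-7-(DecCH2)-1,3-benzoxazol-6-ol (CNP0149771.1), via aminoresorcinol 26 (not isolated)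
Conditions: Zn, AcOH, MeC(OMe)3, 60 °C
Reagents that add atoms: trimethyl orthoacetate, CC(OC)(OC)OC
Why: Zinc in acetic acid cleaves the azo group reductively to the o-aminophenol, which condenses with the orthoester (cyclodehydration) to the 2-methylbenzoxazole, while the remote phenol cannot cyclise and is freed on work-up.

## Compound list

1 | propanal | CCC=O | starting material
2 | but-3-en-2-one | CC(=O)C=C | starting material
3 | (S)-2-methyl-5-oxohexanal | O=C[C@@H](C)CCC(C)=O | intermediate
4 | (S)-4-methylcyclohex-2-en-1-one | O=C1C=C[C@@H](C)CC1 | intermediate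
5 | bromomagnesium (3R,4S)-3,4-dimethylcyclohex-1-en-1-olate | Br[Mg]OC1=C[C@H](C)[C@@H](C)CC1 | intermediate
6 | (S)-3,4-dimethylcyclohex-2-en-1-one | O=C1C=C(C)[C@@H](C)CC1 | intermediate
7 | resorcinol | Oc1cccc(O)c1 | starting material
8 | 1,3-bis(methoxymethoxy)benzene | COCOc1cccc(OCOC)c1 | intermediate
9 | 1-bromo-2,4-bis(methoxymethoxy)benzene | COCOc1ccc(Br)c(OCOC)c1 | intermediate
10 | 1-methoxy-2,4-bis(methoxymethoxy)benzene | COCOc1ccc(OC)c(OCOC)c1 | intermediate
11 | [3-methoxy-2,6-bis(methoxymethoxy)phenyl]lithium | [Li]c1c(OCOC)ccc(OC)c1OCOC | intermediate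
12 | [3-methoxy-2,6-bis(methoxymethoxy)phenyl]methanol | OCc1c(OCOC)ccc(OC)c1OCOC | intermediate
13 | 2-(chloromethyl)-4-methoxy-1,3-bis(methoxymethoxy)benzene | ClCc1c(OCOC)ccc(OC)c1OCOC | intermediate
14 | 3-bromoprop-1-ene (allyl bromide) | C=CCBr | starting material
15 | {[3-methoxy-2,6-bis(methoxymethoxy)phenyl]methyl}magnesium chloride | Cl[Mg]Cc1c(OCOC)ccc(OC)c1OCOC | intermediate
16 | trimethyl{[(3R,4S)-3-{[3-methoxy-2,6-bis(methoxymethoxy)phenyl]methyl}-3,4-dimethylcyclohex-1-en-1-yl]oxy}silane | C[Si](C)(C)OC1=C[C@](C)(Cc2c(OCOC)ccc(OC)c2OCOC)[C@@H](C)CC1 | intermediate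
17 | lithium (3R,4S)-3-{[3-methoxy-2,6-bis(methoxymethoxy)phenyl]methyl}-3,4-dimethylcyclohex-1-en-1-olate | [Li]OC1=C[C@](C)(Cc2c(OCOC)ccc(OC)c2OCOC)[C@@H](C)CC1 | intermediate
18 | (2S,3R,4S)-3-{[3-methoxy-2,6-bis(methoxymethoxy)phenyl]methyl}-3,4-dimethyl-2-(prop-2-en-1-yl)cyclohexan-1-one | COCOc1ccc(OC)c(OCOC)c1C[C@]2(C)[C@@H](C)CCC(=O)[C@H]2CC=C | intermediate
19 | 1-chloro-3-methylbut-2-ene | CC(C)=CCCl | starting material
20 | (3-methylbut-2-en-1-yl)magnesium chloride | CC(C)=CC[Mg]Cl | intermediate
21 | (1R,2S,3R,4S)-3-{[3-methoxy-2,6-bis(methoxymethoxy)phenyl]methyl}-3,4-dimethyl-1-(2-methylbut-3-en-2-yl)-2-(prop-2-en-1-yl)cyclohexan-1-ol | COCOc1ccc(OC)c(OCOC)c1C[C@]2(C)[C@@H](C)CC[C@](O)(C(C)(C)C=C)[C@H]2CC=C | intermediate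
22 | (4aR,7S,8R,8aS)-8-{[3-methoxy-2,6-bis(methoxymethoxy)phenyl]methyl}-4,4,7,8-tetramethyl-1,5,6,7,8,8a-hexahydronaphthalen-4a(4H)-ol | COCOc1ccc(OC)c(OCOC)c1C[C@]2(C)[C@@H](C)CC[C@]3(O)C(C)(C)C=CC[C@@H]23 | intermediate
23 | 4-methoxy-1,3-bis(methoxymethoxy)-2-{[(1R,2S,4aR,8aS)-1,2,4a,5-tetramethyl-1,2,3,4,4a,7,8,8a-octahydronaphthalen-1-yl]methyl}benzene | COCOc1ccc(OC)c(OCOC)c1C[C@]2(C)[C@@H](C)CC[C@@]3(C)C(C)=CCC[C@@H]23 | intermediate
24 | 4-methoxy-2-{[(1R,2S,4aR,8aS)-1,2,4a,5-tetramethyl-1,2,3,4,4a,7,8,8a-octahydronaphthalen-1-yl]methyl}benzene-1,3-diol | COc1ccc(O)c(C[C@]2(C)[C@@H](C)CC[C@@]3(C)C(C)=CCC[C@@H]23)c1O | intermediate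
25 | 4-methoxy-6-[(E)-phenyldiazenyl]-2-{[(1R,2S,4aR,8aS)-1,2,4a,5-tetramethyl-1,2,3,4,4a,7,8,8a-octahydronaphthalen-1-yl]methyl}benzene-1,3-diol | COc1cc(/N=N/c2ccccc2)c(O)c(C[C@]3(C)[C@@H](C)CC[C@@]4(C)C(C)=CCC[C@@H]34)c1O | intermediate
26 | 4-amino-6-methoxy-2-{[(1R,2S,4aR,8aS)-1,2,4a,5-tetramethyl-1,2,3,4,4a,7,8,8a-octahydronaphthalen-1-yl]methyl}benzene-1,3-diol | COc1cc(N)c(O)c(C[C@]2(C)[C@@H](C)CC[C@@]3(C)C(C)=CCC[C@@H]23)c1O | intermediate
27 | 5-methoxy-2-methyl-7-{[(1R,2S,4aR,8aS)-1,2,4a,5-tetramethyl-1,2,3,4,4a,7,8,8a-octahydronaphthalen-1-yl]methyl}-1,3-benzoxazol-6-ol | COc1cc2nc(C)oc2c(C[C@]2(C)[C@@H](C)CC[C@@]3(C)C(C)=CCC[C@@H]23)c1O | target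

## Step count and risks

Total: 13 steps. Longest linear sequence: 11 steps (7 to 27, steps 3–13); the enone branch (steps 1–2) joins at step 8.

The three steps most likely to fail:

Step 8. The hindered benzylic nucleophile must form a quaternary centre next to a tertiary one, and the C2 (future C10) configuration rests on a modest thermodynamic preference. Fallback: set out from lithium enolate 17, generated as in step 8 but without adding 14. O-Acylation with allyl chloroformate gives allyl enol carbonate F1. Decarboxylative Tsuji–Trost allylation with Pd2(dba)3 and a t-Bu-PHOX ligand (both ligand enantiomers screened) then places the allyl group on C2 under ligand control and under neutral conditions that do not epimerise the product. The route is rejoined at 18.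

Step 9. The ketone is hindered, and both the γ-selectivity and the facial selectivity of the addition are needed for the stereochemical course of step 11. Fallback: from 18, lithiated isobutyronitrile (LDA, THF, −78 °C) adds to the ketone to give β-hydroxy nitrile F2. DIBAL-H followed by aqueous acid gives β-hydroxy aldehyde F3, and Wittig methylenation (Ph3P=CH2) returns to 21.

Step 11 (the proposed new step). A 1,2-hydride shift from C10, plain elimination, direct reduction of the first cation or over-reduction of the product alkene could compete with the methyl shift. Fallback with known reactions only: set out from silyl enol ether 16, isolated by non-aqueous work-up after the conjugate addition of step 8. Mukaiyama–Michael addition to pent-1-en-3-one (Sc(OTf)3 cat., CH2Cl2, −78 °C) gives 1,5-diketone F4. KOH in MeOH closes ring A by aldol condensation to octalone F5, in which C10 equilibrates to the required configuration. Me2CuLi adds to the ring-fusion carbon on the face of the ring-fusion hydrogen (cis-fused product), and the enolate is trapped with PhNTf2 as enol triflate F6. Reduction with Pd(OAc)2, PPh3, HCO2H and n-Bu3N gives 23, which is deprotected to 24 by the acid methanolysis of step 11.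

## Further compounds

F1 | step 8 | allyl (3R,4S)-3-{[3-methoxy-2,6-bis(methoxymethoxy)phenyl]methyl}-3,4-dimethylcyclohex-1-en-1-yl carbonate | C=CCOC(=O)OC1=C[C@](C)(Cc2c(OCOC)ccc(OC)c2OCOC)[C@@H](C)CC1
F2 | step 9 | 2-[(1R,2S,3R,4S)-1-hydroxy-3-{[3-methoxy-2,6-bis(methoxymethoxy)phenyl]methyl}-3,4-dimethyl-2-(prop-2-en-1-yl)cyclohexyl]-2-methylpropanenitrile | COCOc1ccc(OC)c(OCOC)c1C[C@]2(C)[C@@H](C)CC[C@](O)(C(C)(C)C#N)[C@H]2CC=C
F3 | step 9 | 2-[(1R,2S,3R,4S)-1-hydroxy-3-{[3-methoxy-2,6-bis(methoxymethoxy)phenyl]methyl}-3,4-dimethyl-2-(prop-2-en-1-yl)cyclohexyl]-2-methylpropanal | COCOc1ccc(OC)c(OCOC)c1C[C@]2(C)[C@@H](C)CC[C@](O)(C(C)(C)C=O)[C@H]2CC=C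
F4 | step 11 | (3R,4S)-3-{[3-methoxy-2,6-bis(methoxymethoxy)phenyl]methyl}-3,4-dimethyl-2-(3-oxopentyl)cyclohexan-1-one (C2 epimer mixture) | COCOc1ccc(OC)c(OCOC)c1C[C@]2(C)[C@@H](C)CCC(=O)C2CCC(=O)CC
F5 | step 11 | (4aS,5R,6S)-5-{[3-methoxy-2,6-bis(methoxymethoxy)phenyl]methyl}-1,5,6-trimethyl-4,4a,5,6,7,8-hexahydronaphthalen-2(3H)-one | COCOc1ccc(OC)c(OCOC)c1C[C@]2(C)[C@@H](C)CCC3=C(C)C(=O)CC[C@@H]23
F6 | step 11 | (4aS,5R,6S,8aR)-5-{[3-methoxy-2,6-bis(methoxymethoxy)phenyl]methyl}-1,5,6,8a-tetramethyl-3,4,4a,5,6,7,8,8a-octahydronaphthalen-2-yl trifluoromethanesulfonate | COCOc1ccc(OC)c(OCOC)c1C[C@]2(C)[C@@H](C)CC[C@@]3(C)C(C)=C(OS(=O)(=O)C(F)(F)F)CC[C@@H]23
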